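The readings stem from a simulated flask for substances that don't exist; the scatter is artificial.

D, the ring, is the product you collect here, and its share drops as the charge of Z rises: 84.1% at 4.4 mM on Friday, 29.1% at 96 mM on Tuesday. Tuesday's D reads 29.0% at 20.0 min and 29.6% at 40.0 min, so expect a finished yield at 50 min; do not wait for more.

| flask | Z | remark | time |
|---|---|---|---|
| Friday's | 4.4 mM | run made earlier |  |
| Tuesday's | 96 mM | run made earlier |  |
| cedar | 150 mM |  | 50 min |
| oak | 100 mM |  | 50 min |
| elm | 60 mM |  | 50 min |
| maple | 8.0 mM |  | 50 min |
| ash | 34 mM |  | 50 min |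

- Friday's (time / min: D / %): 3.00: 76.8; 5.00: 81.9; 8.00: 83.0; 12.0: 84.6; 20.0: 84.1; 40.0: 83.4
- Tuesday's (time / min: D / %): 6.00: 26.1; 12.0: 28.0; 20.0: 29.0; 25.0: 29.0; 30.0: 29.1; 40.0: 29.6

(scatter of a reading: 0.3 percentage points)

- a reading or a percentage of D counts all its forms, free or not

- ranking by amount of D, in percent of the Z charged, from high to low, at 50 min (cedar / oak / elm / maple / ash)
- the amount of D, in percent of the Z charged of the flask you put first, at 50 min
- the amount of D, in percent of the Z charged of the flask you put last, at 50 min

Treat Z as leaving by first-order closure and by a second-order loss. The yield of D is then ln(1+x)/x, where x is the charge over one concentration. Solve this for Tuesday's reading: x = 7.24. The apparent crossover concentration c* = 13.3 mM, the charge at which x is 1 on this curve, is fitted to one of Tuesday's readings, so it carries their scatter and is no constant of the flask. Expect yield to fall as the charge climbs, so rank maple, ash, elm, oak, cedar. Cedar comes to 22.2%. Maple comes to 78.2%, but the same c* gives Friday's flask 86.4%, which is 2.3 percentage points over its reading. Take that off maple: 75.9%.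

The forecast says maple > ash > elm > oak > cedar, with 76% (72% to 79%) and 23% (19% to 26%), since “yield should fall steadily with concentration”.

The flasks give maple > ash > elm > oak > cedar, with maple at 75.6% and cedar at 22.7%.

    Z → D (k = 1.10 min⁻¹)
    2 Z → Q (k = 61.7 M⁻¹ min⁻¹)
    Z + D ⇌ G, settled at all times (K = 230 M⁻¹)

Cedar, charged at 11.3 times the apparent c*, ends at 22.7% D because of the loss of two Z to Q: the same run without that step ends at 95.3%. The neighbour of cedar charged with 380 mM stands at x = 28.7, where c* gives 11.8%. That flask holds 12.3% D at 50.0 min, its forms counted.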